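**Stereochemistry note:** Gardenin C as drawn has no stereocenters and is achiral. No stereochemical control is needed, and the flavone C2=C3 bond is retained throughout.

**Assumptions:**
- 2,3,4-Trimethoxybenzaldehyde and 3-hydroxy-4,5-dimethoxybenzaldehyde are commercial.
- In the Fries step (Step 3), acyl migration can only occur at C6, the one free position ortho to the ester oxygen.

## Retrosynthesis
1. The 5'-OH is revealed last by hydrogenolysis of a benzyl ether (9 → 10).
2. The peri 5-OH is installed by carbonyl-directed Ru-catalysed C5–H hydroxylation of 6,7,8-trimethoxyflavone 8. This is the proposed new step, and it avoids selective 5-O-demethylation among four OMe groups.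
3. The pyranone ring is formed last among the rings, by I2/DMSO oxidative cyclisation of 2'-hydroxychalcone 7. The chalcone comes from Claisen–Schmidt condensation of acetophenone 4 with aldehyde 6.
4. Ring A (acetophenone 4) is made from commercial 2,3,4-trimethoxybenzaldehyde by Dakin oxidation, acetylation and Fries rearrangement. Ring B is a benzyl-protected commercial aldehyde.

## Forward route

**Step 1**
Reactants: 1 (2,3,4-trimethoxybenzaldehyde)
Product: 2 (2,3,4-trimethoxyphenol)
Conditions: (i) mCPBA, NaHCO3, CH2Cl2, 0 °C → rt; (ii) K2CO3, MeOH, rt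
Reagents that add atoms: mCPBA, OOC(=O)c1cccc(Cl)c1 (supplies the phenol O)
Why: Dakin/Baeyer–Villiger oxidation of an aldehyde with ortho- and para-OMe groups, where aryl migration gives the aryl formate. Methanolysis then releases the phenol.

**Step 2**
Reactants: 2 (2,3,4-trimethoxyphenol)
Product: 3 (2,3,4-trimethoxyphenyl acetate)
Conditions: Ac2O, pyridine, cat. DMAP, CH2Cl2, rt
Reagents that add atoms: acetic anhydride, CC(=O)OC(C)=O
Why: Plain O-acylation of a phenol to prepare the Fries substrate.

**Step 3**
Reactants: 3
Product: 4 (1-(2-hydroxy-3,4,5-trimethoxyphenyl)ethan-1-one)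
Conditions: BF3·OEt2 (3 equiv), neat or 1,2-DCE, 80 °C
Reagents that add atoms: none (the acetyl group comes from 3)
Why: Fries rearrangement. The para position is blocked by OMe and only C6 is free ortho to oxygen, so the acyl group goes there with no regiochemical ambiguity. BF3 is used instead of AlCl3 to avoid cleaving the ortho OMe.

**Step 4**
Reactants: 5 (3-hydroxy-4,5-dimethoxybenzaldehyde)
Product: 6 (3-(benzyloxy)-4,5-dimethoxybenzaldehyde)
Conditions: BnBr, K2CO3, DMF, rt
Reagents that add atoms: benzyl bromide, BrCc1ccccc1
Why: Williamson etherification masks the B-ring phenol so that it survives the base and oxidants in Steps 5–7.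

**Step 5**
Reactants: 4 (2'-hydroxy-3',4',5'-trimethoxyacetophenone) and 6
Product: 7 ((E)-3-(3-benzyloxy-4,5-dimethoxyphenyl)-1-(2-hydroxy-3,4,5-trimethoxyphenyl)prop-2-en-1-one)
Conditions: KOH (aq. 50%), EtOH, rt, 24 h
Reagents that add atoms: none
Why: Claisen–Schmidt aldol condensation. The ketone enolate adds to the aldehyde and water is lost to give the trans-chalcone, held as the 2'-hydroxy chalcone by its intramolecular H-bond.

**Step 6**
Reactants: 7
Product: 8 (5'-benzyloxy-3',4',6,7,8-pentamethoxyflavone)
Conditions: I2 (0.2 equiv), DMSO, 130 °C, 3 h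
Reagents that add atoms: none (I2 is catalytic and DMSO is the terminal oxidant)
Why: Oxa-Michael cyclisation to the flavanone, then iodination and elimination (I2/DMSO dehydrogenation) gives the flavone. C2=C3 is set as the aromatic pyranone, and no stereocenter is formed.

**Step 7**
Reactants: 8
Product: 9 (5-hydroxy-5'-benzyloxy-3',4',6,7,8-pentamethoxyflavone)
Conditions: [RuCl2(p-cymene)]2 (5 mol %), PIFA (2 equiv), TFA/TFAA (4:1), DCE, 40 °C; then K2CO3, MeOH/H2O, rt
Reagents that add atoms: PIFA, FC(F)(F)C(=O)OI(OC(=O)C(F)(F)F)c1ccccc1; trifluoroacetic acid, OC(=O)C(F)(F)F (source of the oxygen, delivered as aryl trifluoroacetate and cleaved to OH by K2CO3/MeOH)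
Why: Proposed new method: the C4 carbonyl oxygen binds Ru(II) and directs concerted metalation–deprotonation at C5–H. This is the only C–H that can form a five-membered ruthenacycle, because C3–H would need a four-membered one and ring B has no directing group. PIFA oxidises Ru(II) to Ru(IV), C–O reductive elimination with trifluoroacetate gives the 5-OCOCF3 arene, and basic methanolysis gives the chelated 5-OH. The closest known reactions are Ru(II)/PIFA ketone-directed ortho C–H hydroxylation of aryl ketones and carbonyl-directed C5–H functionalisation of chromones. The new element is applying it to a fully substituted, very electron-rich 6,7,8-trimethoxyflavone that carries an aryl benzyl ether. No new stereocenter is formed.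

**Step 8**
Reactants: 9
Product: 10 (gardenin C as specified: 5,5'-dihydroxy-3',4',6,7,8-pentamethoxyflavone)
Conditions: H2 (1 atm), 10% Pd/C, EtOAc/EtOH, rt, 1–2 h (monitored)
Reagents that add atoms: none (hydrogen only; toluene is lost)
Why: Hydrogenolysis of the aryl benzyl ether. The 5-OH, the OMe groups and the flavone C2=C3 survive the short, mild reaction.

**Atom check:** 8 is C27H26O8 and 9 is C27H26O9 (one O added at C5). Removing the benzyl group (C7H6) from 9 gives C20H20O9. That is the target: 5 OMe + 2 OH + flavone core = C15H5O2 + 5 × CH3 + 2 OH.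

## Compound list
1 | 2,3,4-trimethoxybenzaldehyde | COc1ccc(C=O)c(OC)c1OC | starting material
2 | 2,3,4-trimethoxyphenol | COc1ccc(O)c(OC)c1OC | intermediate
3 | 2,3,4-trimethoxyphenyl acetate | COc1ccc(OC(C)=O)c(OC)c1OC | intermediate
4 | 2'-hydroxy-3',4',5'-trimethoxyacetophenone | CC(=O)c1cc(OC)c(OC)c(OC)c1O | intermediate
5 | 3-hydroxy-4,5-dimethoxybenzaldehyde | COc1cc(C=O)cc(O)c1OC | starting material
6 | 3-(benzyloxy)-4,5-dimethoxybenzaldehyde | COc1cc(C=O)cc(OCc2ccccc2)c1OC | intermediate
7 | (E)-chalcone from 4 and 6 | COc1cc(/C=C/C(=O)c2cc(OC)c(OC)c(OC)c2O)cc(OCc2ccccc2)c1OC | intermediate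
8 | 5'-benzyloxy-3',4',6,7,8-pentamethoxyflavone | COc1cc(-c2cc(=O)c3cc(OC)c(OC)c(OC)c3o2)cc(OCc2ccccc2)c1OC | intermediate
9 | 5-hydroxy-5'-benzyloxy-3',4',6,7,8-pentamethoxyflavone | COc1cc(-c2cc(=O)c3c(O)c(OC)c(OC)c(OC)c3o2)cc(OCc2ccccc2)c1OC | intermediate
10 | Gardenin C (target) | COc1cc(-c2cc(=O)c3c(O)c(OC)c(OC)c(OC)c3o2)cc(O)c1OC | target

## Totals
- Total steps: 8
- Longest linear sequence: 7 (1 → 2 → 3 → 4 → 7 → 8 → 9 → 10, i.e. Steps 1, 2, 3, 5, 6, 7, 8)

## Three steps most likely to fail
1. **Step 7 (proposed new C5–H hydroxylation).** PIFA/TFA may oxidise the electron-rich ring B or cleave the benzyl ether, and the hindered, electron-rich C5–H may metalate poorly.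
   - Fallback (known chemistry, different approach): build the 5-OMe into ring A. Fries-acylate commercial 3,4,5-trimethoxyphenol, then do Duff formylation, Dakin oxidation and selective 3'-O-methylation to give 2'-hydroxy-3',4',5',6'-tetramethoxyacetophenone. Continue with Claisen–Schmidt and I2/DMSO, remove the benzyl group by H2/Pd-C, then selectively cleave the peri 5-OMe with BCl3 (CH2Cl2, −78 → 0 °C).
2. **Step 3 (Fries rearrangement).** It could give low yield or partial demethylation or deacylation.
   - Fallback: protect 2 as its MOM ether, ortho-lithiate at C6 (s-BuLi/TMEDA, THF, −78 °C), quench with N-methoxy-N-methylacetamide, and remove the MOM group with HCl/MeOH to give 4.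
3. **Step 6 (I2/DMSO cyclisation, or the preceding chalcone).** The benzyl ether may be lost under HI-generating conditions, or the 3'-OMe-hindered chalcone may be sluggish.
   - Fallback: Baker–Venkataraman route. Acylate 4 with 3-benzyloxy-4,5-dimethoxybenzoyl chloride, rearrange with KOtBu/THF to the 1,3-diketone, then cyclodehydrate under mild Mitsunobu-type conditions (PPh3/DIAD) to give 8.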